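The synthesis rests on one disconnection in the dihydrofuran ring. C2 is bonded both to the ring oxygen O1 and to the carbinol carbon C(CH3)2–O, so this carbon can first be hung on O1 as a mixed acetone ketal and then moved to C2. A rhodium carbenoid flanked by two identical ortho ketal oxygens is trapped as a five-membered oxonium ylide. Its [1,2]-shift forms O1–C2, C2–C(CH3)2 and the furanone ring in one operation. The precursor is a mirror-symmetric 2,6-bis(2-benzyloxyprop-2-yloxy)phenyl diazomethyl ketone. Hydroxyl-directed reduction (trans), camphanate resolution, C5 acetylation para to O1 and a Claisen–Schmidt condensation complete brosimacutin G.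

Key step: step 4

Remark on numbering and stereochemistry: benzofuran numbering (O1, C2, C3, C3a, C4–C7, C7a) is used. The target is (2S,3S), so the C3 hydroxyl is trans to the C2 side chain. Compounds 9–11 are racemic and configurationally labile at C2, 12 is the racemic trans diol, and everything from 13 on is a single stereoisomer.

Remark on design: the enone carbonyl is bonded to C5, so C5 receives an acetyl group. Outer-sphere reductions of 2-substituted benzofuran-3(2H)-ones attack anti to the C2 substituent and give cis alcohols. The trans relationship is therefore set by intramolecular hydride delivery, and the absolute configuration is secured by resolution directly afterwards.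

Assumption: the aryl ketals 3–9 are taken to need acid-free handling (base-washed glassware, Et3N-buffered silica).

Step 1
Reactants: 1 2-bromobenzene-1,3-diol (2-bromoresorcinol); 2 benzyl isopropenyl ether
Product: 3 2-bromo-1,3-bis(2-benzyloxypropan-2-yloxy)benzene
Conditions: 2 (3 equiv), PPTS (5 mol %), CH2Cl2, 0 °C → rt; Et3N quench
Reagents that add atoms: none
Why: Acid-catalysed Markovnikov addition of phenols to an enol ether (mixed-ketal formation, as in 2-alkoxyprop-2-yl protection) is fast for these two unchelated phenols, and running it on the bromide rather than on a 2-acylresorcinol avoids phenols that are deactivated by hydrogen bonding to a carbonyl group.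

Step 2
Reactants: 3 2-bromo-1,3-bis(2-benzyloxypropan-2-yloxy)benzene
Product: 5 1-[2,6-bis(2-benzyloxypropan-2-yloxy)phenyl]ethanone, via aryllithium 4 (not isolated)
Conditions: n-BuLi (1.05 equiv), THF, −78 °C; MeC(O)N(OMe)Me, −78 → 0 °C; pH 7 buffer
Reagents that add atoms: N-methoxy-N-methylacetamide, CC(=O)N(C)OC; n-butyllithium, [Li]CCCC (lithium of 4 only)
Why: Bromine–lithium exchange at −78 °C outruns benzylic deprotonation, and the Weinreb ketone synthesis stops at the methyl ketone because the chelated tetrahedral adduct survives until the neutral quench.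

Step 3
Reactants: 5 1-[2,6-bis(2-benzyloxypropan-2-yloxy)phenyl]ethanone
Product: 7 1-[2,6-bis(2-benzyloxypropan-2-yloxy)phenyl]-2-diazoethanone, via trifluoroacetyl ketone 6 (not isolated)
Conditions: LiN(SiMe3)2, THF, −78 °C; CF3CO2CH2CF3, −78 °C; pH 7 buffer; then MsN3, Et3N, H2O (1 equiv), MeCN, rt; dilute NaOH wash
Reagents that add atoms: methanesulfonyl azide, CS(=O)(=O)N=[N+]=[N-]; 2,2,2-trifluoroethyl trifluoroacetate, O=C(OCC(F)(F)F)C(F)(F)F (trifluoroacetyl group of 6 only)
Why: Detrifluoroacetylative Regitz-type diazo transfer (kinetic enolate, Claisen trifluoroacetylation to activate the methyl ketone, diazo transfer with loss of the trifluoroacetyl group) runs entirely under basic conditions that the acid-labile ketals tolerate.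

Step 4
Reactants: 7 1-[2,6-bis(2-benzyloxypropan-2-yloxy)phenyl]-2-diazoethanone
Product: 9 2-(2-benzyloxypropan-2-yl)-4-(2-benzyloxypropan-2-yloxy)benzofuran-3(2H)-one (racemic), via oxonium ylide 8 (not isolated)
Conditions: Rh2(OAc)4 (1 mol %), 4 Å MS, CH2Cl2, rt, slow addition of 7
Reagents that add atoms: none
Why: Proposed new method: Rh2(OAc)4 expels N2 from 7 to give an electrophilic rhodium carbenoid, a lone pair of an ortho ketal oxygen attacks the carbenoid carbon (five-membered closure, exo with respect to the Rh=C bond, forming O1–C2), and the oxonium ylide 8 discharges itself by a Stevens [1,2]-shift of the 2-benzyloxyprop-2-yl group from O1 to C2. The O1–C(ketal) bond is the weakest bond at the oxonium centre, because its cleavage leaves a tertiary alpha-alkoxy radical or an oxocarbenium ion paired with the aromatic benzofuran-3-olate (or its radical), and collapse of this caged pair at carbon makes the C2–C(CH3)2 bond. The closest known reactions are the conversion of ortho-alkoxy- and ortho-allyloxy-diazoacetophenones into benzofuran-3(2H)-ones through cyclic oxonium ylides and the [1,2]-shift of acetal or ketal carbons in oxonium ylides of aliphatic diazoketones; an aryl mixed ketal has not served as the migrating group. The new stereocentre C2 is formed racemic and needs no control, since it stays epimerisable through the aromatic enol. Site selectivity is secured by the mirror symmetry of 7 (either ortho oxygen gives the same product) and by the kinetic preference for a five-membered ylide over a seven-membered one at the benzyloxy oxygen, while C- over O-recombination and suppression of proton loss from a ketal methyl group are favoured by the non-basic, dilute, room-temperature conditions. Any O-bound enol ketal should be convertible into 9 by a trace of Lewis acid, because C-alkylation is the thermodynamic outcome.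

Step 5
Reactants: 9 2-(2-benzyloxypropan-2-yl)-4-(2-benzyloxypropan-2-yloxy)benzofuran-3(2H)-one
Product: 11 4-hydroxy-2-(2-hydroxypropan-2-yl)benzofuran-3(2H)-one (racemic), via aryl hemiketal 10 (not isolated)
Conditions: H2 (1 atm), Pd/C (10 wt %), EtOAc, rt
Reagents that add atoms: none
Why: One hydrogenolysis cleaves both O-benzyl bonds (the tertiary ether gives the tertiary alcohol, the aryl ketal gives a hemiketal that sheds acetone), while the electron-rich vinylogous-ester ketone stays intact, as it does when aurones are hydrogenated to 2-benzylbenzofuran-3(2H)-ones.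

Step 6
Reactants: 11 4-hydroxy-2-(2-hydroxypropan-2-yl)benzofuran-3(2H)-one
Product: 12 trans-2-(2-hydroxypropan-2-yl)-2,3-dihydrobenzofuran-3,4-diol (racemate of the 2S,3S and 2R,3R forms)
Conditions: Me4NBH(OAc)3 (5 equiv), MeCN/AcOH, −30 → 0 °C; aq. NaHCO3
Reagents that add atoms: none
Why: In this Evans–Saksena reduction the tertiary hydroxyl exchanges onto boron and delivers hydride through a six-membered transition state to the face of C3 that carries the side chain, so the new C3 hydroxyl should end up trans to it, whereas the in-plane, hydrogen-bonded C4 phenol cannot place a B–H bond over the carbonyl and the reagent does not reduce undirected ketones.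

Step 7
Reactants: 12 trans-2-(2-hydroxypropan-2-yl)-2,3-dihydrobenzofuran-3,4-diol (racemic)
Product: 13 (2S,3S)-3-hydroxy-2-(2-hydroxypropan-2-yl)-2,3-dihydrobenzofuran-4-yl (1S,4R)-camphanate
Conditions: (1S)-(−)-camphanic chloride (1.0 equiv), Et3N, THF/CH2Cl2, −20 → 0 °C; separation of the two diastereomers (SiO2 or crystallisation)
Reagents that add atoms: (1S)-(−)-camphanic chloride, ClC(=O)[C@@]12CC[C@@](C)(C(=O)O1)C2(C)C
Why: Chemoselective acylation of the most acidic hydroxyl (the C4 phenol) with a hindered enantiopure acid chloride gives two diastereomeric aryl esters for a classical resolution, which forms no stereocentre but selects the (2S,3S) series, to be assigned by X-ray analysis against the known camphanoyl centres.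

Step 8
Reactants: 13 (2S,3S)-3-hydroxy-2-(2-hydroxypropan-2-yl)-2,3-dihydrobenzofuran-4-yl (1S,4R)-camphanate
Product: 14 (2S,3S)-5-bromo-3-hydroxy-2-(2-hydroxypropan-2-yl)-2,3-dihydrobenzofuran-4-yl (1S,4R)-camphanate
Conditions: NBS (1.0 equiv), MeCN, 0 °C → rt, dark
Reagents that add atoms: N-bromosuccinimide, O=C1CCC(=O)N1Br
Why: In this electrophilic aromatic bromination the C4 oxygen is switched off as an ester, so the ring oxygen O1 is the dominant donor and directs NBS to its para position C5, as in the bromination of 3-alkoxyphenyl esters para to the alkoxy group, with C7 only ortho-activated.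

Step 9
Reactants: 14 (2S,3S)-5-bromo-3-hydroxy-2-(2-hydroxypropan-2-yl)-2,3-dihydrobenzofuran-4-yl (1S,4R)-camphanate
Product: 16 (2S,3S)-5-acetyl-3-hydroxy-2-(2-hydroxypropan-2-yl)-2,3-dihydrobenzofuran-4-yl (1S,4R)-camphanate, via enol ether 15 (not isolated)
Conditions: Bu3SnC(OEt)=CH2, Pd(PPh3)4 (5 mol %), toluene, 90 °C; then 5% aq. oxalic acid, THF, 0 °C
Reagents that add atoms: tributyl(1-ethoxyvinyl)stannane, CCCC[Sn](CCCC)(CCCC)C(=C)OCC; water, O
Why: Stille coupling with an acetyl anion equivalent, followed by hydrolysis of the very labile alpha-aryl enol ether, places the methyl ketone on C5 at the oxidation level the chalcone needs, under neutral to weakly acidic conditions that leave the ester, the benzylic alcohol and both stereocentres untouched.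

Step 10
Reactants: 16 (2S,3S)-5-acetyl-3-hydroxy-2-(2-hydroxypropan-2-yl)-2,3-dihydrobenzofuran-4-yl (1S,4R)-camphanate; 17 4-hydroxybenzaldehyde
Product: 19 brosimacutin G, via free hydroxyacetophenone 18 (not isolated)
Conditions: KOH (50% aq., excess), EtOH, 0 °C → rt; AcOH to pH 6, 0 °C
Reagents that add atoms: none
Why: Hydroxide first saponifies the activated aryl ester, and the liberated 2-hydroxyacetophenone then undergoes Claisen–Schmidt condensation with the aldehyde, with E1cB dehydration giving the conjugated (E)-enone, while C2 and C3 carry no acidic hydrogen and keep their configuration.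

Compound list
1 | 2-bromobenzene-1,3-diol (2-bromoresorcinol) | Oc1cccc(O)c1Br | starting material
2 | benzyl isopropenyl ether (2-benzyloxypropene) | C=C(C)OCc1ccccc1 | starting material
3 | 2-bromo-1,3-bis(2-benzyloxypropan-2-yloxy)benzene | CC(C)(OCc1ccccc1)Oc1cccc(OC(C)(C)OCc2ccccc2)c1Br | intermediate
4 | 2,6-bis(2-benzyloxypropan-2-yloxy)phenyllithium | [Li]c1c(OC(C)(C)OCc2ccccc2)cccc1OC(C)(C)OCc1ccccc1 | intermediate
5 | 1-[2,6-bis(2-benzyloxypropan-2-yloxy)phenyl]ethanone | CC(=O)c1c(OC(C)(C)OCc2ccccc2)cccc1OC(C)(C)OCc1ccccc1 | intermediate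
6 | 1-[2,6-bis(2-benzyloxypropan-2-yloxy)phenyl]-4,4,4-trifluorobutane-1,3-dione | O=C(CC(=O)C(F)(F)F)c1c(OC(C)(C)OCc2ccccc2)cccc1OC(C)(C)OCc1ccccc1 | intermediate
7 | 1-[2,6-bis(2-benzyloxypropan-2-yloxy)phenyl]-2-diazoethanone | [N-]=[N+]=CC(=O)c1c(OC(C)(C)OCc2ccccc2)cccc1OC(C)(C)OCc1ccccc1 | intermediate
8 | 1-(2-benzyloxypropan-2-yl)-4-(2-benzyloxypropan-2-yloxy)-3-oxo-2,3-dihydrobenzofuran-1-ium-2-ide (oxonium ylide) | O=C1[CH-][O+](C(C)(C)OCc2ccccc2)c2cccc(OC(C)(C)OCc3ccccc3)c12 | intermediate
9 | 2-(2-benzyloxypropan-2-yl)-4-(2-benzyloxypropan-2-yloxy)benzofuran-3(2H)-one, racemic | CC(C)(OCc1ccccc1)C1Oc2cccc(OC(C)(C)OCc3ccccc3)c2C1=O | intermediate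
10 | 2-(2-hydroxypropan-2-yl)-4-(2-hydroxypropan-2-yloxy)benzofuran-3(2H)-one, racemic | CC(C)(O)Oc1cccc2OC(C(C)(C)O)C(=O)c12 | intermediate
11 | 4-hydroxy-2-(2-hydroxypropan-2-yl)benzofuran-3(2H)-one, racemic | CC(C)(O)C1Oc2cccc(O)c2C1=O | intermediate
12 | trans-2-(2-hydroxypropan-2-yl)-2,3-dihydrobenzofuran-3,4-diol, racemate (both enantiomers written) | CC(C)(O)[C@H]1Oc2cccc(O)c2[C@@H]1O.CC(C)(O)[C@@H]1Oc2cccc(O)c2[C@H]1O | intermediate
13 | (2S,3S)-3-hydroxy-2-(2-hydroxypropan-2-yl)-2,3-dihydrobenzofuran-4-yl (1S,4R)-camphanate | CC(C)(O)[C@H]1Oc2cccc(OC(=O)[C@@]34CC[C@@](C)(C(=O)O3)C4(C)C)c2[C@@H]1O | intermediate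
14 | (2S,3S)-5-bromo-3-hydroxy-2-(2-hydroxypropan-2-yl)-2,3-dihydrobenzofuran-4-yl (1S,4R)-camphanate | CC(C)(O)[C@H]1Oc2ccc(Br)c(OC(=O)[C@@]34CC[C@@](C)(C(=O)O3)C4(C)C)c2[C@@H]1O | intermediate
15 | (2S,3S)-5-(1-ethoxyvinyl)-3-hydroxy-2-(2-hydroxypropan-2-yl)-2,3-dihydrobenzofuran-4-yl (1S,4R)-camphanate | CC(C)(O)[C@H]1Oc2ccc(C(=C)OCC)c(OC(=O)[C@@]34CC[C@@](C)(C(=O)O3)C4(C)C)c2[C@@H]1O | intermediate
16 | (2S,3S)-5-acetyl-3-hydroxy-2-(2-hydroxypropan-2-yl)-2,3-dihydrobenzofuran-4-yl (1S,4R)-camphanate | CC(C)(O)[C@H]1Oc2ccc(C(C)=O)c(OC(=O)[C@@]34CC[C@@](C)(C(=O)O3)C4(C)C)c2[C@@H]1O | intermediate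
17 | 4-hydroxybenzaldehyde | O=Cc1ccc(O)cc1 | starting material
18 | 1-[(2S,3S)-3,4-dihydroxy-2-(2-hydroxypropan-2-yl)-2,3-dihydrobenzofuran-5-yl]ethanone | CC(C)(O)[C@H]1Oc2ccc(C(C)=O)c(O)c2[C@@H]1O | intermediate
19 | brosimacutin G, (E)-1-[(2S,3S)-3,4-dihydroxy-2-(2-hydroxypropan-2-yl)-2,3-dihydrobenzofuran-5-yl]-3-(4-hydroxyphenyl)prop-2-en-1-one | CC(C)(O)[C@H]1Oc2ccc(C(=O)/C=C/c3ccc(O)cc3)c(O)c2[C@@H]1O | target

Total step count: 10. Longest linear sequence: 10 steps (1 → 19).

Steps most likely to fail

1. Step 4 (bears the label).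
   - What may go wrong: the ylide may collapse by proton transfer from a ketal methyl group to the carbanion, with loss of the enol ether. The separated fragments may recombine at the enolate oxygen. The carbenoid may be intercepted by the more basic benzyloxy oxygen through a seven-membered ylide. Adventitious acid may strip the ketals before nitrogen is lost.
   - Fallback with known chemistry, setting out from 7: aqueous acetic acid hydrolyses both ketals and protonates the diazo carbon, and an ortho phenol displaces nitrogen to give 4-hydroxybenzofuran-3(2H)-one F1. Double silylation (Me3SiOTf, Et3N, CH2Cl2, 0 °C) gives 3,4-bis(trimethylsilyloxy)benzofuran F2. Its Mukaiyama aldol addition to acetone (TiCl4, CH2Cl2, −78 °C, bicarbonate work-up) makes the C2–C(CH3)2 bond and comes back to the route at 11.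

2. Step 7.
   - What may go wrong: the two diastereomeric esters may differ too little to be separated. The acyl group may also creep from the C4 oxygen to the C3 oxygen under the basic conditions.
   - Fallback, setting out from 12: the enantiomers are separated directly by preparative chromatography on a chiral stationary phase to give (2S,3S)-2-(2-hydroxypropan-2-yl)-2,3-dihydrobenzofuran-3,4-diol F3. F3 is then acylated with the same acid chloride, now only as protecting and deactivating group, and comes back to the route at 13.

3. Step 10.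
   - What may go wrong: the aldehyde is deactivated as its phenoxide, so the condensation may be sluggish. Long exposure to strong base invites Baker–Venkataraman-type acyl transfer before saponification, oxa-Michael closure to the flavanone on work-up, or reversible addition chemistry at C3 with erosion of the trans configuration.
   - Fallback, setting out from 16: saponification and condensation with commercial 4-(allyloxy)benzaldehyde, a markedly better electrophile that allows a short base contact, give (E)-3-[4-(allyloxy)phenyl]-1-[(2S,3S)-3,4-dihydroxy-2-(2-hydroxypropan-2-yl)-2,3-dihydrobenzofuran-5-yl]prop-2-en-1-one F4. Deallylation catalysed by zerovalent palladium (Pd(PPh3)4, K2CO3, MeOH, rt) comes back to the route at 19.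

Further compounds
F1 | step 4 | 4-hydroxybenzofuran-3(2H)-one | O=C1COc2cccc(O)c12
F2 | step 4 | 3,4-bis(trimethylsilyloxy)benzofuran | C[Si](C)(C)Oc1coc2cccc(O[Si](C)(C)C)c12
F3 | step 7 | (2S,3S)-2-(2-hydroxypropan-2-yl)-2,3-dihydrobenzofuran-3,4-diol | CC(C)(O)[C@H]1Oc2cccc(O)c2[C@@H]1O
F4 | step 10 | (E)-3-[4-(allyloxy)phenyl]-1-[(2S,3S)-3,4-dihydroxy-2-(2-hydroxypropan-2-yl)-2,3-dihydrobenzofuran-5-yl]prop-2-en-1-one | CC(C)(O)[C@H]1Oc2ccc(C(=O)/C=C/c3ccc(OCC=C)cc3)c(O)c2[C@@H]1O
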